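The cyclohexenone ring (C1 carbonyl, C2=C3–Me, C4–OH, C5–geranylgeranyl, C6H2) is cut at C2–C3 and C5–C6 into an acetone 1,3-dianion equivalent (C6–C1–C2, as the dianion of allyl acetoacetate) and an acyclic C3–C5 unit: a methyl ketone (C3) bearing an O-carbonate at C4 and a chloride at C5. In one operation the dianion terminus adds to the C3 ketone, the aldolate is locked as a C3/C4 cyclic carbonate, and the enolate carbon displaces the C5 chloride with inversion. The step exploits the 1,3-relationship of C2 and C6 across the C1 carbonyl and maps the cis C4–OH/C5 side chain onto an anti chlorohydrin; mild elimination then releases the enone.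

Key step: step 6

Remark: ring atoms are numbered C1 (carbonyl carbon), C2 (=CH), C3 (C–CH3), C4 (CH–OH), C5 (CH bearing the geranylgeranyl group) and C6 (CH2); the ester-bearing C6 of 14 is configurationally labile and is written without a descriptor.

Step 1
Reactants: 1 geranylgeraniol
Product: 2 geranylgeranyl bromide
Conditions: PBr3 (0.4 equiv), Et2O, −10 °C
Reagents that add atoms: phosphorus tribromide, BrP(Br)Br
Why: Bromination of a primary allylic alcohol through its phosphite ester is an SN2 substitution at C1 that should proceed without allylic transposition or loss of alkene geometry.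

Step 2
Reactants: 2 geranylgeranyl bromide; 3 acetonitrile
Product: 4 homologated nitrile
Conditions: MeCN (5 equiv), n-BuLi, THF, −78 °C; then 2, −78 to 0 °C
Reagents that add atoms: none
Why: SN2 alkylation of lithioacetonitrile at the unsubstituted terminus of the allylic bromide should add the two carbons that become C5 and C4, the excess of nucleophile suppressing dialkylation.

Step 3
Reactants: 4 homologated nitrile
Product: 5 γ,δ-unsaturated aldehyde
Conditions: i-Bu2AlH, CH2Cl2, −78 °C; aqueous potassium sodium tartrate
Reagents that add atoms: water, O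
Why: Partial reduction of a nitrile with i-Bu2AlH stops at the N-aluminated aldimine, which should hydrolyse on work-up to the aldehyde without touching the isolated alkenes.

Step 4
Reactants: 5 γ,δ-unsaturated aldehyde
Product: 6 (2R)-2-chloro aldehyde
Conditions: NCS, 2,5-diphenylpyrrolidine (10 mol %, the antipode that gives the 2R chloride), CH2Cl2, −20 °C
Reagents that add atoms: N-chlorosuccinimide, O=C1CCC(=O)N1Cl
Why: Enamine-mediated organocatalytic α-chlorination should deliver chlorine to the enamine face left open by the C2-symmetric amine and so set the chloride stereocenter (the future C5), the enamine being far more nucleophilic than the trisubstituted alkenes.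

Step 5
Reactants: 6 (2R)-2-chloro aldehyde; 7 ethyl vinyl ether
Product: 10 α-(phenoxycarbonyloxy) β-chloro methyl ketone, via chlorohydrin lithium alkoxide 8 (not isolated), via enol ether carbonate 9 (not isolated)
Conditions: 7, t-BuLi, THF, −78 to 0 °C; 6, −78 °C; PhOCOCl, −78 to −30 °C; then 0.5 M HCl, THF, 0 °C
Reagents that add atoms: phenyl chloroformate, O=C(Cl)Oc1ccccc1; water, O
Why: 1,2-Addition of the acetyl anion equivalent 1-ethoxyvinyllithium to the α-chloro aldehyde should follow the Cornforth (polar Felkin–Anh) model and attack anti to the C–Cl bond, setting C4 in the 1,2-anti chlorohydrin, whose alkoxide is acylated before it can close to an epoxide, after which mild acid hydrolysis of the enol ether reveals the methyl ketone.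

Step 6
Reactants: 10 α-(phenoxycarbonyloxy) β-chloro methyl ketone; 11 allyl acetoacetate
Product: 14 cis-fused bicyclic carbonate β-keto ester, via aldol adduct 12 (not isolated), via cyclic carbonate 13 (not isolated)
Conditions: 11, NaH then n-BuLi, THF, 0 °C; 10, −78 to 0 °C; then DMPU, 40 °C
Reagents that add atoms: none
Why: The terminal carbanion of the acetoacetate dianion (the future C2) adds to the C3 ketone in an aldol addition, the tertiary alkoxide attacks the neighbouring phenyl carbonate (5-exo-trig acyl transfer) and expels phenoxide, which blocks retro-aldol cleavage and ties C3–O and C4–O into a cyclic carbonate, and the remaining stabilised enolate carbon (C6) then displaces the C5 chloride (6-exo-tet C-alkylation) to close the carbocycle. The closest known reaction type is the cyclisation of 1,3-dicarbonyl dianions with 1,3-dielectrophiles, here a dianion aldol addition followed by intramolecular β-keto ester alkylation. C3 is set by Felkin–Anh addition anti to the C4–O bond, which places C2 and C5 cis on the carbonate ring so that the six-membered ring can close cis-fused, and this centre and the labile C6 are erased in step 7. C5 is set by SN2 inversion of the defined chloride, which turns the anti chlorohydrin into the cis arrangement of C4–O and the C5 side chain, while C4 is untouched. The step needs carbonyl addition to outrun deprotonation at C4 (which would eliminate HCl), secured by the low temperature and the activated α-acyloxy ketone, and C- over O-alkylation, favoured for six-ring closure of a β-keto ester enolate; no iodide is added, so that C5 cannot be scrambled by halide exchange.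

Step 7
Reactants: 14 cis-fused bicyclic carbonate β-keto ester
Product: 16 target hydroxy enone, via keto carbonate 15 (not isolated)
Conditions: Pd(PPh3)4 (5 mol %), morpholine, THF, 23 °C; then DBU, 0 °C
Reagents that add atoms: none
Why: Tsuji–Trost deallylation transfers the allyl group to morpholine, the β-keto acid decarboxylates to 15, and E1cB elimination of the β-carbonate at C3 should form the C2=C3 enone while the C4 carbonate half-ester loses CO2 to give the free hydroxyl with C4 and C5 unchanged.

Compound list
1 | (2E,6E,10E)-3,7,11,15-tetramethylhexadeca-2,6,10,14-tetraen-1-ol (geranylgeraniol) | CC(C)=CCC/C(C)=C/CC/C(C)=C/CC/C(C)=C/CO | starting material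
2 | (2E,6E,10E)-1-bromo-3,7,11,15-tetramethylhexadeca-2,6,10,14-tetraene (geranylgeranyl bromide) | CC(C)=CCC/C(C)=C/CC/C(C)=C/CC/C(C)=C/CBr | intermediate
3 | acetonitrile | CC#N | starting material
4 | (4E,8E,12E)-5,9,13,17-tetramethyloctadeca-4,8,12,16-tetraenenitrile | CC(C)=CCC/C(C)=C/CC/C(C)=C/CC/C(C)=C/CCC#N | intermediate
5 | (4E,8E,12E)-5,9,13,17-tetramethyloctadeca-4,8,12,16-tetraenal | CC(C)=CCC/C(C)=C/CC/C(C)=C/CC/C(C)=C/CCC=O | intermediate
6 | (2R,4E,8E,12E)-2-chloro-5,9,13,17-tetramethyloctadeca-4,8,12,16-tetraenal | CC(C)=CCC/C(C)=C/CC/C(C)=C/CC/C(C)=C/C[C@@H](Cl)C=O | intermediate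
7 | ethyl vinyl ether | C=COCC | starting material
8 | (3S,4R,6E,10E,14E)-4-chloro-2-ethoxy-7,11,15,19-tetramethylicosa-1,6,10,14,18-pentaen-3-ol (formed as its lithium alkoxide) | CC(C)=CCC/C(C)=C/CC/C(C)=C/CC/C(C)=C/C[C@@H](Cl)[C@@H](O)C(=C)OCC | intermediate (not isolated)
9 | (3S,4R,6E,10E,14E)-4-chloro-2-ethoxy-7,11,15,19-tetramethylicosa-1,6,10,14,18-pentaen-3-yl phenyl carbonate | CC(C)=CCC/C(C)=C/CC/C(C)=C/CC/C(C)=C/C[C@@H](Cl)[C@@H](OC(=O)Oc1ccccc1)C(=C)OCC | intermediate (not isolated)
10 | (3S,4R,6E,10E,14E)-4-chloro-7,11,15,19-tetramethyl-2-oxoicosa-6,10,14,18-tetraen-3-yl phenyl carbonate | CC(C)=CCC/C(C)=C/CC/C(C)=C/CC/C(C)=C/C[C@@H](Cl)[C@@H](OC(=O)Oc1ccccc1)C(C)=O | intermediate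
11 | allyl acetoacetate (prop-2-enyl 3-oxobutanoate) | CC(=O)CC(=O)OCC=C | starting material
12 | prop-2-enyl (5S,6S,7R,9E,13E,17E)-7-chloro-5-hydroxy-5,10,14,18,22-pentamethyl-3-oxo-6-(phenoxycarbonyloxy)tricosa-9,13,17,21-tetraenoate (formed as its alkoxide enolate) | CC(C)=CCC/C(C)=C/CC/C(C)=C/CC/C(C)=C/C[C@@H](Cl)[C@@H](OC(=O)Oc1ccccc1)[C@@](C)(O)CC(=O)CC(=O)OCC=C | intermediate (not isolated)
13 | prop-2-enyl 4-[(4S,5S)-5-[(1R,3E,7E,11E)-1-chloro-4,8,12,16-tetramethylheptadeca-3,7,11,15-tetraenyl]-4-methyl-2-oxo-1,3-dioxolan-4-yl]-3-oxobutanoate (formed as its enolate) | CC(C)=CCC/C(C)=C/CC/C(C)=C/CC/C(C)=C/C[C@@H](Cl)[C@H]1OC(=O)O[C@@]1(C)CC(=O)CC(=O)OCC=C | intermediate (not isolated)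
14 | prop-2-enyl (3aS,7R,7aR)-3a-methyl-2,5-dioxo-7-[(2E,6E,10E)-3,7,11,15-tetramethylhexadeca-2,6,10,14-tetraenyl]hexahydro-1,3-benzodioxole-6-carboxylate (cis-fused; epimers at the ester-bearing carbon) | CC(C)=CCC/C(C)=C/CC/C(C)=C/CC/C(C)=C/C[C@@H]1C(C(=O)OCC=C)C(=O)C[C@]2(C)OC(=O)O[C@H]12 | intermediate
15 | (3aS,7R,7aR)-3a-methyl-7-[(2E,6E,10E)-3,7,11,15-tetramethylhexadeca-2,6,10,14-tetraenyl]hexahydro-1,3-benzodioxole-2,5-dione | CC(C)=CCC/C(C)=C/CC/C(C)=C/CC/C(C)=C/C[C@@H]1CC(=O)C[C@]2(C)OC(=O)O[C@H]12 | intermediate (not isolated)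
16 | (4R,5R)-4-hydroxy-3-methyl-5-[(2E,6E,10E)-3,7,11,15-tetramethylhexadeca-2,6,10,14-tetraenyl]cyclohex-2-en-1-one | CC(C)=CCC/C(C)=C/CC/C(C)=C/CC/C(C)=C/C[C@@H]1CC(=O)C=C(C)[C@@H]1O | target

Total step count: 7. Longest linear sequence: 7 steps (1 to 16).

Steps most likely to fail

Step 6. The strongly basic dianion may take a proton from C4 of 10 instead of adding to the ketone, with loss of chloride by elimination. The aldolate may also revert before the carbonate closes, and displacement of the secondary chloride next to the oxygenated carbon may be slow or go through oxygen. The fallback separates the two bond formations and makes the first under Lewis acid instead of base, setting out from 10 and 11. Compound 11 would be silylated (Et3N/Me3SiCl, then LiN(i-Pr)2/Me3SiCl) to the bis(trimethylsilyl) dienol ether F1. The terminal carbon of F1 would add to the ketone of 10 in a vinylogous Mukaiyama aldol reaction (BF3·OEt2, CH2Cl2, −78 °C) to give, after desilylating work-up, the hydroxy keto ester 12 as an isolated compound. Cs2CO3 in DMF at 40 °C would then close the cyclic carbonate (13) and the carbocycle, returning to the route at 14.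

Step 5. Facial selectivity in the addition may be poor, the basic vinyllithium may enolise 6 and erode the chloride stereocenter, or the alkoxide may close to an epoxide before it is acylated. The fallback introduces the acetyl unit as an alkyne, setting out from 6. Ethynylmagnesium bromide (THF, −78 °C), a less basic nucleophile that should also add anti to the C–Cl bond, would give the propargylic chlorohydrin F2. Phenyl chloroformate and pyridine would give its phenyl carbonate F3. Markovnikov hydration of the terminal alkyne catalysed by Ph3PAuNTf2 in wet dioxane, assisted by the neighbouring carbonate carbonyl, would return to the route at 10.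

Step 4. NCS may chlorinate the trisubstituted alkenes of the chain, and the enantiopurity of 6 may erode through enamine or enol equilibration. The fallback sets the chloride stereocenter under auxiliary control on a cold enolate, setting out from 4. Alkaline hydrolysis (KOH, aqueous ethylene glycol, heat) would give the acid F4. Acylation of (4R)-4-benzyloxazolidin-2-one through the pivalic mixed anhydride would give the imide F5. Its sodium enolate (NaN(SiMe3)2, THF, −78 °C) would be chlorinated by NCS on the face opposite the benzyl group to give the (2R)-chloro imide F6. LiBH4 would release the auxiliary and give the chloro alcohol F7, and Dess–Martin oxidation would return to the route at 6.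

Further compounds
F1 | step 6 | 1-(prop-2-enyloxy)-1,3-bis(trimethylsilyloxy)buta-1,3-diene | C=CCOC(O[Si](C)(C)C)=CC(=C)O[Si](C)(C)C
F2 | step 5 | (3S,4R,6E,10E,14E)-4-chloro-7,11,15,19-tetramethylicosa-6,10,14,18-tetraen-1-yn-3-ol | CC(C)=CCC/C(C)=C/CC/C(C)=C/CC/C(C)=C/C[C@@H](Cl)[C@@H](O)C#C
F3 | step 5 | (3S,4R,6E,10E,14E)-4-chloro-7,11,15,19-tetramethylicosa-6,10,14,18-tetraen-1-yn-3-yl phenyl carbonate | CC(C)=CCC/C(C)=C/CC/C(C)=C/CC/C(C)=C/C[C@@H](Cl)[C@@H](OC(=O)Oc1ccccc1)C#C
F4 | step 4 | (4E,8E,12E)-5,9,13,17-tetramethyloctadeca-4,8,12,16-tetraenoic acid | CC(C)=CCC/C(C)=C/CC/C(C)=C/CC/C(C)=C/CCC(=O)O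
F5 | step 4 | (4R)-4-benzyl-3-[(4E,8E,12E)-5,9,13,17-tetramethyloctadeca-4,8,12,16-tetraenoyl]oxazolidin-2-one | CC(C)=CCC/C(C)=C/CC/C(C)=C/CC/C(C)=C/CCC(=O)N1[C@H](Cc2ccccc2)COC1=O
F6 | step 4 | (4R)-4-benzyl-3-[(2R,4E,8E,12E)-2-chloro-5,9,13,17-tetramethyloctadeca-4,8,12,16-tetraenoyl]oxazolidin-2-one | CC(C)=CCC/C(C)=C/CC/C(C)=C/CC/C(C)=C/C[C@@H](Cl)C(=O)N1[C@H](Cc2ccccc2)COC1=O
F7 | step 4 | (2R,4E,8E,12E)-2-chloro-5,9,13,17-tetramethyloctadeca-4,8,12,16-tetraen-1-ol | CC(C)=CCC/C(C)=C/CC/C(C)=C/CC/C(C)=C/C[C@@H](Cl)CO
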